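The pyranone ring is disconnected at three bonds, C8a–O1, C4a–C4 and O1–C2, back to an aryne and a 2-alkynoic acid. The plan exploits the ortho relationship of O1 (on C8a) and the C4 carbonyl (on C4a) on the benzene ring, with the C5 oxygen next to C4a serving as the regiochemical director: one fluoride-triggered operation inserts the aryne into the acid C–O bond and closes the pyranone 6-endo, the acid supplying both heterocyclic oxygens. The aryne precursor is a hexasubstituted ortho-trimethylsilylphenyl triflate bearing two methoxy and two methyl groups; its partner is hexacos-2-ynoic acid. Demethylation then gives the target.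

Key step: step 8

Remark on the chemistry: the target has no stereocentre, its side chain is read as unbranched tricosyl (C23), and both phenolic oxygens are carried as methyl ethers until the last step.

Step 1
Reactants: 1 2,4-dimethoxy-3-methylbenzaldehyde
Product: 3 1,3-dimethoxy-2,4-dimethylbenzene, via benzylic alcohol 2 (not isolated)
Conditions: H2 (4 atm), 10% Pd/C, AcOH, 40 °C
Reagents that add atoms: none
Why: Catalytic hydrogenation of the aldehyde followed by benzylic C–O hydrogenolysis, which should be fast because the ortho and para methoxy groups stabilise the benzylic cation-like transition state, while the ring and the aryl ethers are inert to Pd/C.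

Step 2
Reactants: 3 1,3-dimethoxy-2,4-dimethylbenzene
Product: 4 1-bromo-2,4-dimethoxy-3,5-dimethylbenzene
Conditions: NBS, MeCN, 0 °C → rt, dark
Reagents that add atoms: N-bromosuccinimide, O=C1CCC(=O)N1Br
Why: Electrophilic aromatic bromination, directed to the one ring CH that is ortho to one methoxy group and para to the other, the remaining CH being meta to both.

Step 3
Reactants: 4 1-bromo-2,4-dimethoxy-3,5-dimethylbenzene
Product: 7 2,4-dimethoxy-3,5-dimethylphenol, via aryllithium 5 (not isolated), via dimethyl arylboronate 6 (not isolated)
Conditions: n-BuLi, THF, −78 °C; B(OMe)3, −78 °C → rt; AcOH, 30% H2O2, 0 °C → rt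
Reagents that add atoms: hydrogen peroxide, OO
Why: Bromine–lithium exchange, borylation and boronate oxidation (1,2-aryl shift from boron to oxygen) should convert C–Br into C–OH without touching the ethers.

Step 4
Reactants: 7 2,4-dimethoxy-3,5-dimethylphenol
Product: 8 2-bromo-4,6-dimethoxy-3,5-dimethylphenol
Conditions: NBS, CH2Cl2, −40 → 0 °C
Reagents that add atoms: N-bromosuccinimide, O=C1CCC(=O)N1Br
Why: Electrophilic bromination of the phenol at its only unsubstituted ring carbon, which lies ortho to the hydroxyl group, so no regiochemical choice arises.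

Step 5
Reactants: 8 2-bromo-4,6-dimethoxy-3,5-dimethylphenol
Product: 11 2,4-dimethoxy-3,5-dimethyl-6-(trimethylsilyl)phenyl trifluoromethanesulfonate, via trimethylsilyl ether 9 (not isolated), via lithium phenoxide 10 (not isolated)
Conditions: HMDS, THF, reflux, then evaporation; n-BuLi, THF, −100 °C; Tf2O, −100 °C → rt
Reagents that add atoms: hexamethyldisilazane, C[Si](C)(C)N[Si](C)(C)C; trifluoromethanesulfonic anhydride, O=S(=O)(OS(=O)(=O)C(F)(F)F)C(F)(F)F
Why: O-silylation, bromine–lithium exchange and anionic 1,3 O-to-C silyl shift (retro-Brook rearrangement) place silicon ortho to the phenoxide, which Tf2O then traps, the standard entry to ortho-silylaryl triflates.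

Step 6
Reactants: 12 1-(trimethylsilyl)propyne; 13 1-bromodocosane
Product: 16 pentacos-1-yne, via lithiated silylpropyne 14 (not isolated), via silylalkyne 15 (not isolated)
Conditions: n-BuLi, THF, −78 → −20 °C; 13, DMPU, −20 °C → rt; then MeOH, K2CO3, rt
Reagents that add atoms: none
Why: Propargylic lithiation of the silylpropyne and SN2 alkylation with the primary bromide at the carbon remote from silicon, followed in the same flask by methoxide-mediated protodesilylation of the alkynylsilane.

Step 7
Reactants: 16 pentacos-1-yne
Product: 18 hexacos-2-ynoic acid, via lithium acetylide 17 (not isolated)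
Conditions: n-BuLi, THF, 0 °C; CO2 (g), 0 °C → rt; aq. HCl
Reagents that add atoms: carbon dioxide, O=C=O
Why: Deprotonation of the terminal alkyne and carboxylation of the lithium acetylide with carbon dioxide, a standard route to alk-2-ynoic acids.

Step 8
Reactants: 11 2,4-dimethoxy-3,5-dimethyl-6-(trimethylsilyl)phenyl trifluoromethanesulfonate; 18 hexacos-2-ynoic acid
Product: 21 5,7-dimethoxy-6,8-dimethyl-2-tricosyl-4H-chromen-4-one, via aryne 19 (not isolated), via ortho-hydroxyaryl ynone 20 (not isolated)
Conditions: 11 (1.5 equiv), CsF (4 equiv), THF, 125 °C, sealed tube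
Reagents that add atoms: none
Why: Fluoride removes the silyl group of 11 with loss of triflate to release aryne 19; the carboxylate of 18 bonds through oxygen to the aryne carbon that has the methyl neighbour (future C8a), the carbanion left at C4a adds to the ester carbonyl in a 4-exo-trig step, and collapse of the strained four-membered alkoxide gives the ortho-acyl phenoxide of 20, so that C8a–O1 and C4a–C4 are in place. The phenoxide should then add to the β-carbon of its own ynone in a 6-endo-dig conjugate addition that forms O1–C2 and the pyranone ring, the allenolate being protonated at C3 by the bifluoride that holds the former acid proton. The closest known reaction type is the fluoride-mediated insertion of arynes into the C–O bond of carboxylic acids to give ortho-hydroxyaryl ketones, including its tandem version in which an acid with a conjugated C–C multiple bond closes to the benzopyranone in the same flask. No stereocentre is created. The one selectivity required is the sense of carboxylate addition: the C5 methoxy group inductively polarises the aryne carbon beside it (C4a), so the oxygen nucleophile should bond to the remote carbon C8a and the carbanion should develop next to the oxygen substituent, while the C8 methyl group beside the attacked carbon exerts only a small opposing steric effect. The 6-endo mode should prevail over 5-exo because only attack at the β-carbon gives a stabilised allenolate, and the aprotic medium supports this.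

Step 9
Reactants: 21 5,7-dimethoxy-6,8-dimethyl-2-tricosyl-4H-chromen-4-one
Product: 22 5,7-dihydroxy-6,8-dimethyl-2-tricosyl-4H-chromen-4-one
Conditions: BBr3 (6 equiv), CH2Cl2, −78 °C → rt; then H2O
Reagents that add atoms: none
Why: BBr3 demethylation of aryl methyl ethers, in which bromide attacks the methyl groups of the boron-complexed ethers (the C5 ether is further activated by chelation to the C4 carbonyl), while the pyranone, the alkyl chain and the C-methyl groups should be inert.

Compound list
1 | 2,4-dimethoxy-3-methylbenzaldehyde | COc1ccc(C=O)c(OC)c1C | starting material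
2 | (2,4-dimethoxy-3-methylphenyl)methanol | COc1ccc(CO)c(OC)c1C | intermediate
3 | 1,3-dimethoxy-2,4-dimethylbenzene | COc1ccc(C)c(OC)c1C | intermediate
4 | 1-bromo-2,4-dimethoxy-3,5-dimethylbenzene | COc1c(Br)cc(C)c(OC)c1C | intermediate
5 | (2,4-dimethoxy-3,5-dimethylphenyl)lithium | COc1c([Li])cc(C)c(OC)c1C | intermediate
6 | dimethyl (2,4-dimethoxy-3,5-dimethylphenyl)boronate | COB(OC)c1cc(C)c(OC)c(C)c1OC | intermediate
7 | 2,4-dimethoxy-3,5-dimethylphenol | COc1c(O)cc(C)c(OC)c1C | intermediate
8 | 2-bromo-4,6-dimethoxy-3,5-dimethylphenol | COc1c(O)c(Br)c(C)c(OC)c1C | intermediate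
9 | (2-bromo-4,6-dimethoxy-3,5-dimethylphenoxy)trimethylsilane | COc1c(O[Si](C)(C)C)c(Br)c(C)c(OC)c1C | intermediate
10 | lithium 2,4-dimethoxy-3,5-dimethyl-6-(trimethylsilyl)phenolate | COc1c([O-])c([Si](C)(C)C)c(C)c(OC)c1C.[Li+] | intermediate
11 | 2,4-dimethoxy-3,5-dimethyl-6-(trimethylsilyl)phenyl trifluoromethanesulfonate | COc1c(C)c(OC)c(C)c([Si](C)(C)C)c1OS(=O)(=O)C(F)(F)F | intermediate
12 | 1-(trimethylsilyl)propyne | CC#C[Si](C)(C)C | starting material
13 | 1-bromodocosane | CCCCCCCCCCCCCCCCCCCCCCBr | starting material
14 | [3-(trimethylsilyl)prop-2-yn-1-yl]lithium | [Li]CC#C[Si](C)(C)C | intermediate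
15 | trimethyl(pentacos-1-yn-1-yl)silane | CCCCCCCCCCCCCCCCCCCCCCCC#C[Si](C)(C)C | intermediate
16 | pentacos-1-yne | CCCCCCCCCCCCCCCCCCCCCCCC#C | intermediate
17 | (pentacos-1-yn-1-yl)lithium | CCCCCCCCCCCCCCCCCCCCCCCC#C[Li] | intermediate
18 | hexacos-2-ynoic acid | CCCCCCCCCCCCCCCCCCCCCCCC#CC(=O)O | intermediate
19 | 3,5-dimethoxy-4,6-dimethylbenzyne (1,2-didehydro-3,5-dimethoxy-4,6-dimethylbenzene) | COC1=C(C)C(OC)=C(C)C#C1 | intermediate
20 | 1-(2-hydroxy-4,6-dimethoxy-3,5-dimethylphenyl)hexacos-2-yn-1-one | CCCCCCCCCCCCCCCCCCCCCCCC#CC(=O)c1c(O)c(C)c(OC)c(C)c1OC | intermediate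
21 | 5,7-dimethoxy-6,8-dimethyl-2-tricosyl-4H-chromen-4-one | CCCCCCCCCCCCCCCCCCCCCCCc1cc(=O)c2c(OC)c(C)c(OC)c(C)c2o1 | intermediate
22 | 5,7-dihydroxy-6,8-dimethyl-2-tricosyl-4H-chromen-4-one | CCCCCCCCCCCCCCCCCCCCCCCc1cc(=O)c2c(O)c(C)c(O)c(C)c2o1 | target

Total step count: 9. Longest linear sequence: 7 steps (steps 1–5, 8 and 9); steps 6 and 7 make the acid in parallel.

Steps most likely to fail

1. Step 8. The carbanion formed after carboxylate addition lies ortho to a methoxy group and beside a crowded ester, so proton capture from bifluoride or unreacted acid may outrun the 4-exo acyl shift and stop the sequence at the O-aryl alkynoate. The alkynoate may also decarboxylate at this temperature, or the ynone phenoxide may close in the 5-exo mode. The fallback sets out from 11 and returns at 21. It uses the aryne for the C–O bond only, makes the C–C bond by Fries rearrangement and closes the pyranone by Claisen condensation and cyclodehydration. Treatment of 11 with CsF and excess acetic acid in MeCN at room temperature, where O-arylation with proton quench is the expected course, should give 3,5-dimethoxy-2,4-dimethylphenyl acetate F1, the acetate adding to aryne 19 in the same sense as in step 8. Fries rearrangement with BF3·OEt2 at 90 °C moves the acetyl group to the only unsubstituted ring carbon and should give 1-(2-hydroxy-4,6-dimethoxy-3,5-dimethylphenyl)ethan-1-one F2. Its dianion (LiHMDS, THF, −78 °C → rt) is acylated with methyl tetracosanoate to 1-(2-hydroxy-4,6-dimethoxy-3,5-dimethylphenyl)hexacosane-1,3-dione F3. Acid-catalysed cyclodehydration (TsOH, toluene, reflux) then closes the ring to 21.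

2. Step 5. n-Butyllithium may attack silicon of the aryl silyl ether instead of bromine, or the aryllithium may be protonated before the O-to-C silyl shift, so that silicon never reaches the ring. The preceding bromination of the electron-rich para-methoxyphenol is also open to oxidation. The fallback sets out from 7 and returns at 11, replacing halogenation and silyl migration by directed ortho-metalation. Phenol 7 is carbamoylated (ClCONEt2, NaH, THF) to 2,4-dimethoxy-3,5-dimethylphenyl diethylcarbamate F4. Deprotonation with s-BuLi/TMEDA in THF at −78 °C at the only ring CH, which is ortho to the carbamate, should give [2-(diethylcarbamoyloxy)-3,5-dimethoxy-4,6-dimethylphenyl]lithium F5. Quenching with TMSCl gives 2,4-dimethoxy-3,5-dimethyl-6-(trimethylsilyl)phenyl diethylcarbamate F6. Reductive cleavage of the carbamate (LiAlH4, THF, reflux) frees 2,4-dimethoxy-3,5-dimethyl-6-(trimethylsilyl)phenol F7, and triflation (Tf2O, pyridine, CH2Cl2, 0 °C) gives 11.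

3. Step 6. The ambident propargyl/allenyl anion may be alkylated through its allenyl terminus, and the SN2 displacement on the waxy, poorly soluble C22 bromide may be slow enough for elimination or anion decay to compete. The fallback sets out from 13 and returns at 15, with the polarity of the coupling reversed. Bromide 13 is converted with Mg in THF into docosylmagnesium bromide F8, which is coupled with 3-bromo-1-(trimethylsilyl)prop-1-yne under CuBr·SMe2 catalysis (THF, −30 °C → rt). The silyl group blocks attack at the alkyne terminus, so direct substitution should give 15. Desilylation with K2CO3/MeOH as in step 6 then gives 16.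

Further compounds
F1 | step 8 | 3,5-dimethoxy-2,4-dimethylphenyl acetate | CC(=O)Oc1cc(OC)c(C)c(OC)c1C
F2 | step 8 | 1-(2-hydroxy-4,6-dimethoxy-3,5-dimethylphenyl)ethan-1-one | CC(=O)c1c(O)c(C)c(OC)c(C)c1OC
F3 | step 8 | 1-(2-hydroxy-4,6-dimethoxy-3,5-dimethylphenyl)hexacosane-1,3-dione | CCCCCCCCCCCCCCCCCCCCCCCC(=O)CC(=O)c1c(O)c(C)c(OC)c(C)c1OC
F4 | step 5 | 2,4-dimethoxy-3,5-dimethylphenyl diethylcarbamate | CCN(CC)C(=O)Oc1cc(C)c(OC)c(C)c1OC
F5 | step 5 | [2-(diethylcarbamoyloxy)-3,5-dimethoxy-4,6-dimethylphenyl]lithium | CCN(CC)C(=O)Oc1c([Li])c(C)c(OC)c(C)c1OC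
F6 | step 5 | 2,4-dimethoxy-3,5-dimethyl-6-(trimethylsilyl)phenyl diethylcarbamate | CCN(CC)C(=O)Oc1c([Si](C)(C)C)c(C)c(OC)c(C)c1OC
F7 | step 5 | 2,4-dimethoxy-3,5-dimethyl-6-(trimethylsilyl)phenol | COc1c(O)c([Si](C)(C)C)c(C)c(OC)c1C
F8 | step 6 | docosylmagnesium bromide | CCCCCCCCCCCCCCCCCCCCCC[Mg]Br
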